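**Plan**

1. Locants are abietane locants: ring A = C1–C5, C10; ring B = C5–C10; ring C = C8, C9, C11–C14; C19 = lactone C=O on C4; C20 = OCH2 on C10. Ar = 2,3,5-trimethoxy-4-(propan-2-yl)phenyl, i.e. ring C attached through C9.
2. Retrosynthetic cuts, in order: the C11/C14 phenols (from methyl ethers by way of the quinone); C7–C8 (Friedel–Crafts, ring B); O–C19 of the lactone, with C20 raised to CO2H; C1–C10 together with C5–C6 (Michael addition, then Claisen ring contraction of a δ-lactone); C5=C10 and O–C20 of that lactone (Knoevenagel, ester); C4–CH3 and C4–C5 (enolate alkylations); C3–C4 (aldol); C9–C10 (aryllithium plus oxirane).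
3. Forward: ring C is bought; arylacetic acid 10 (C9–C10–C20) is joined to the chain C1–C5/C19 and closed to a temporary six-membered lactone O–C20(=O)–C10=C5–C4–C3; the key step contracts this lactone to ring A; the C19–O–C20 lactone, ring B and the hydroquinone follow in that order.
4. Enabling feature: C10 carries C20, which at the acid oxidation level can be tied through oxygen to C3, and C3 is reached from C10 over C5 and C4. With C1=C2 as a vinyl group on C3, the lactone enolate C10=C20–O–C3–C2=C1 is a Claisen 1,5-diene. Its [3,3] shift forms C1–C10, spends the helper C3–O bond and releases C20 as an acid that differs from the C19 ester.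
5. Stereochemistry: only C3 comes from a chiral reagent (Sharpless kinetic resolution). C3 controls C4 (two Fráter–Seebach alkylations), C3 and C4 control C5 (conjugate addition), and C3 is converted into C10 by the suprafacial shift and disappears. The remaining helpers (C2=C3, the acid level of C20, three O-methyl groups) are removed in steps 13, 14 and 16.

Key step: step 12

**Route**

Step 1
Reactants: 1 1,2,4-trimethoxybenzene; 2 acetone
Product: 4 2-(2,3,6-trimethoxyphenyl)propan-2-ol, via aryllithium 3 (not isolated)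
Conditions: n-BuLi, THF, 0 °C to rt; then acetone, −78 °C to rt; H2O
Reagents that add atoms: none
Why: Directed ortho-metalation removes the hydrogen flanked by two methoxy groups, and the aryllithium adds to acetone (1,2-addition).

Step 2
Reactants: 4 2-(2,3,6-trimethoxyphenyl)propan-2-ol
Product: 5 1,2,4-trimethoxy-3-(propan-2-yl)benzene
Conditions: Et3SiH, CF3CO2H, CH2Cl2, 0 °C to rt
Reagents that add atoms: none
Why: Ionic hydrogenation, in which the tertiary benzylic alcohol ionises in acid and the cation takes hydride from the silane.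

Step 3
Reactants: 5 1,2,4-trimethoxy-3-(propan-2-yl)benzene; 6 oxirane
Product: 8 2-Ar-ethan-1-ol, via aryllithium 7 (not isolated)
Conditions: n-BuLi, N,N,N',N'-tetramethylethylenediamine, Et2O, 0 °C to rt; then oxirane, −78 °C to rt; H2O
Reagents that add atoms: none
Why: Directed ortho-metalation should occur at the ring hydrogen next to the vicinal dimethoxy pair (future C9), which is ortho to one and meta to two methoxy groups, whereas the other hydrogen is para to a methoxy group and its neighbouring methoxy group is turned away by the isopropyl group; the aryllithium then opens oxirane (SN2).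

Step 4
Reactants: 8 2-Ar-ethan-1-ol
Product: 10 Ar-acetic acid, via aldehyde 9 (not isolated)
Conditions: 2,2,6,6-tetramethylpiperidin-1-oxyl (cat.), NaOCl (cat.), NaClO2, MeCN/phosphate buffer pH 6.7, 35 °C
Reagents that add atoms: sodium chlorite, [Na+].[O-]Cl=O
Why: Nitroxyl-catalysed oxidation of the primary alcohol to the aldehyde and chlorite oxidation to the acid in one pot, with only catalytic hypochlorite so that chlorination of the electron-rich ring stays low.

Step 5
Reactants: 11 methyl acetate; 12 acrolein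
Product: 14 methyl (±)-3-hydroxypent-4-enoate, via lithium enolate 13 (not isolated)
Conditions: LiN(iPr)2, THF, −78 °C; then acrolein, −78 °C; H2O
Reagents that add atoms: none
Why: Kinetic aldol addition of the lithium ester enolate to the carbonyl carbon of acrolein (1,2-addition at low temperature).

Step 6
Reactants: 14 methyl (±)-3-hydroxypent-4-enoate
Product: 15 methyl (3R)-3-hydroxypent-4-enoate
Conditions: Ti(OiPr)4 (cat.), L-(+)-diisopropyl tartrate (cat.), tBuOOH (0.6 equiv), 4 Å molecular sieves, CH2Cl2, −20 °C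
Reagents that add atoms: none
Why: Sharpless kinetic resolution, in which L-(+)-tartrate should epoxidise the (3S)-allylic alcohol faster (its carbinol hydrogen lies on the face of oxygen delivery), so that the (3R)-alcohol remains; this is the only stereocentre set by a chiral reagent.

Step 7
Reactants: 15 methyl (3R)-3-hydroxypent-4-enoate
Product: 17 methyl (2S,3S)-2-[(benzyloxy)methyl]-3-hydroxypent-4-enoate, via dianion 16 (not isolated)
Conditions: LiN(iPr)2 (2.2 equiv), THF, −78 to −20 °C; then BnOCH2Cl, −78 to −20 °C; H2O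
Reagents that add atoms: benzyl chloromethyl ether, ClCOCc1ccccc1
Why: Fráter–Seebach alkylation, in which the chelated dilithium alkoxide–enolate is alkylated on the face opposite the vinyl group to give the anti product.

Step 8
Reactants: 17 methyl (2S,3S)-2-[(benzyloxy)methyl]-3-hydroxypent-4-enoate
Product: 19 methyl (2R,3S)-2-[(benzyloxy)methyl]-3-hydroxy-2-methylpent-4-enoate, via dianion 18 (not isolated)
Conditions: LiN(iPr)2 (2.2 equiv), THF/DMPU, −78 to −40 °C; then MeI, −78 to −40 °C; H2O
Reagents that add atoms: iodomethane, CI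
Why: Second Fráter–Seebach alkylation, in which methyl iodide again enters the lithium chelate opposite the vinyl group, so that the quaternary carbon (future C4) carries the CH2OBn arm (future C5) and the methyl group in the relative positions needed for the 4α-methyl/4β-carboxyl pattern.

Step 9
Reactants: 19 methyl (2R,3S)-2-[(benzyloxy)methyl]-3-hydroxy-2-methylpent-4-enoate; 10 Ar-acetic acid
Product: 20 methyl (2R,3S)-2-[(benzyloxy)methyl]-2-methyl-3-[(Ar-acetyl)oxy]pent-4-enoate
Conditions: N,N'-dicyclohexylcarbodiimide, 4-(dimethylamino)pyridine (cat.), CH2Cl2, 0 °C to rt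
Reagents that add atoms: none
Why: Steglich esterification of the hindered secondary allylic alcohol; acylating before the aldehyde is unveiled blocks retro-aldol cleavage of the C3–C4 bond.

Step 10
Reactants: 20 methyl (2R,3S)-2-[(benzyloxy)methyl]-2-methyl-3-[(Ar-acetyl)oxy]pent-4-enoate
Product: 21 methyl (2R,3S)-2-(hydroxymethyl)-2-methyl-3-[(Ar-acetyl)oxy]pent-4-enoate
Conditions: BCl3, pentamethylbenzene, CH2Cl2, −78 °C; then MeOH
Reagents that add atoms: none
Why: Lewis-acid cleavage of the alkyl benzyl ether at low temperature with pentamethylbenzene as benzyl-cation trap, conditions under which aryl methyl ethers, the alkene and the esters should survive.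

Step 11
Reactants: 21 methyl (2R,3S)-2-(hydroxymethyl)-2-methyl-3-[(Ar-acetyl)oxy]pent-4-enoate
Product: 23 methyl (2S,3R)-2-ethenyl-3-methyl-6-oxo-5-Ar-3,6-dihydro-2H-pyran-3-carboxylate, via aldehyde 22 (not isolated)
Conditions: Dess–Martin periodinane, CH2Cl2, rt; filtration; then 1,8-diazabicyclo[5.4.0]undec-7-ene, MeCN, rt to 40 °C
Reagents that add atoms: none
Why: Oxidation of the primary alcohol, then intramolecular Knoevenagel condensation in which the arylacetate enolate adds to the non-enolisable aldehyde (six-membered ring) and water is lost (E1cB) to the conjugated 3-aryl-5,6-dihydropyran-2-one.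

Step 12
Reactants: 23 methyl (2S,3R)-2-ethenyl-3-methyl-6-oxo-5-Ar-3,6-dihydro-2H-pyran-3-carboxylate; 24 tert-butyl acetate
Product: 29 (1R,5S,6S)-6-(2-tert-butoxy-2-oxoethyl)-5-(methoxycarbonyl)-5-methyl-1-Ar-cyclohex-3-ene-1-carboxylic acid, via lithium ester enolate 25 (not isolated), via lithium lactone enolate 26 (not isolated), via silyl ketene acetal 27 (not isolated), via silyl ester 28 (not isolated)
Conditions: LiN(iPr)2, 24, THF, −78 °C; then 23, −78 °C; tBuMe2SiCl, (Me2N)3PO, −78 °C to rt; PhMe, 110 °C; 1 M HCl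
Reagents that add atoms: none
Why: The lithium enolate of tert-butyl acetate adds in Michael fashion to C5 of 23 from the ring face opposite the pseudo-axial C4 methyl group and the C3 vinyl group (axial attack on the half-chair), and the α-aryl lactone enolate 26 is O-silylated to ketene acetal 27. On heating, 27 undergoes an Ireland–Claisen [3,3]-sigmatropic shift through a boat-like transition state shaped like bicyclo[2.2.2]octane, in which the vinyl group on C3 reaches across the lactone ring to C10, so that C1–C10 forms as C3–O breaks; hydrolysis of silyl ester 28 gives acid 29. The closest known reaction types are the tandem Michael addition/Ireland–Claisen rearrangement of allyl enoates and the Claisen ring contraction of silyl ketene acetals of 6-vinyl δ-lactones to cyclohex-3-ene-1-carboxylic acids. Ring A (C1, C2, C3, C4, C5, C10) is closed by this pericyclic ring contraction, the six-membered lactone becoming a six-membered carbocycle with a C2=C3 double bond. C5 is set by substrate control from C3 and C4, and C10 by suprafacial chirality transfer from C3, because the ring tether lets C1 reach only the face of C10=C20 on which the vinyl group lies, so that C20 must end cis to C19 and trans to the hydrogen on C5. The step needs 1,4- over 1,2-addition and O- over C-silylation, which are secured by the stabilised α-aryl enolate formed on 1,4-addition, the absence of acidic γ-hydrogens in 23 (C4 is quaternary) and the polar additive.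

Step 13
Reactants: 29 (1R,5S,6S)-6-(2-tert-butoxy-2-oxoethyl)-5-(methoxycarbonyl)-5-methyl-1-Ar-cyclohex-3-ene-1-carboxylic acid
Product: 30 (1R,2S,3S)-2-(2-tert-butoxy-2-oxoethyl)-3-(methoxycarbonyl)-3-methyl-1-Ar-cyclohexane-1-carboxylic acid
Conditions: H2 (1 atm), Pd/C, EtOAc, rt
Reagents that add atoms: none
Why: Heterogeneous hydrogenation of the cis-disubstituted ring alkene C2=C3, which creates no stereocentre and leaves the arene, the esters and the acid untouched.

Step 14
Reactants: 30 (1R,2S,3S)-2-(2-tert-butoxy-2-oxoethyl)-3-(methoxycarbonyl)-3-methyl-1-Ar-cyclohexane-1-carboxylic acid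
Product: 32 tert-butyl [(1S,5R,9R)-1-methyl-2-oxo-5-Ar-3-oxabicyclo[3.3.1]nonan-9-yl]acetate, via hydroxy diester 31 (not isolated)
Conditions: BH3·SMe2, THF, 0 °C to rt; MeOH; then 1,8-diazabicyclo[5.4.0]undec-7-ene (cat.), PhMe, 80 °C
Reagents that add atoms: none
Why: Borane reduces the free C20 acid much faster than the methyl and tert-butyl esters, and the C20 alcohol, held 1,3-diaxial to the C19 methyl ester, should then close the δ-lactone by base-catalysed transesterification while the tert-butyl ester is inert.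

Step 15
Reactants: 32 tert-butyl [(1S,5R,9R)-1-methyl-2-oxo-5-Ar-3-oxabicyclo[3.3.1]nonan-9-yl]acetate
Product: 34 (4S,5R,10R)-11,12,14-trimethoxy-7-oxoabieta-8,11,13-trien-19,20-olide, via carboxylic acid 33 (not isolated)
Conditions: CF3CO2H, CH2Cl2, rt; then (CF3CO)2O, 0 °C to rt
Reagents that add atoms: none
Why: Acidolysis of the tert-butyl ester, then intramolecular Friedel–Crafts acylation through the mixed trifluoroacetic anhydride at C8, the only free ring position (para to the C12 and ortho to the C14 methoxy group), which closes ring B trans-fused because both the aryl group and the acetic acid arm are equatorial on ring A.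

Step 16
Reactants: 34 (4S,5R,10R)-11,12,14-trimethoxy-7-oxoabieta-8,11,13-trien-19,20-olide
Product: 36 (4S,5R,10R)-11,14-dihydroxy-12-methoxy-7-oxoabieta-8,11,13-trien-19,20-olide, via quinone 35 (not isolated)
Conditions: (NH4)2Ce(NO3)6, MeCN/H2O, 0 °C; then Na2S2O4, H2O/EtOAc, rt, under Ar
Reagents that add atoms: water, O
Why: Oxidative demethylation of the para-dimethoxy pair (C11, C14) should give the 12-methoxy-para-quinone with water supplying the two quinone oxygens and the C12 methoxy group retained, and dithionite reduces the quinone to the hydroquinone.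

**Compound list**

1 | 1,2,4-trimethoxybenzene | COc1ccc(OC)c(OC)c1 | starting material
2 | acetone | CC(C)=O | starting material
3 | (2,3,6-trimethoxyphenyl)lithium | [Li]c1c(OC)ccc(OC)c1OC | intermediate
4 | 2-(2,3,6-trimethoxyphenyl)propan-2-ol | CC(C)(O)c1c(OC)ccc(OC)c1OC | intermediate
5 | 1,2,4-trimethoxy-3-(propan-2-yl)benzene | CC(C)c1c(OC)ccc(OC)c1OC | intermediate
6 | oxirane | C1CO1 | starting material
7 | [2,3,5-trimethoxy-4-(propan-2-yl)phenyl]lithium | [Li]c1cc(OC)c(C(C)C)c(OC)c1OC | intermediate
8 | 2-[2,3,5-trimethoxy-4-(propan-2-yl)phenyl]ethan-1-ol | OCCc1cc(OC)c(C(C)C)c(OC)c1OC | intermediate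
9 | [2,3,5-trimethoxy-4-(propan-2-yl)phenyl]acetaldehyde | O=CCc1cc(OC)c(C(C)C)c(OC)c1OC | intermediate
10 | [2,3,5-trimethoxy-4-(propan-2-yl)phenyl]acetic acid | OC(=O)Cc1cc(OC)c(C(C)C)c(OC)c1OC | intermediate
11 | methyl acetate | COC(C)=O | starting material
12 | acrolein (prop-2-enal) | C=CC=O | starting material
13 | lithium 1-methoxyethenolate | [Li+].[O-]C(=C)OC | intermediate
14 | methyl (±)-3-hydroxypent-4-enoate | C=CC(O)CC(=O)OC | intermediate
15 | methyl (3R)-3-hydroxypent-4-enoate | C=C[C@H](O)CC(=O)OC | intermediate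
16 | dilithium alkoxide–enolate of 15 | [Li+].[Li+].C=C[C@H]([O-])C=C([O-])OC | intermediate
17 | methyl (2S,3S)-2-[(benzyloxy)methyl]-3-hydroxypent-4-enoate | C=C[C@H](O)[C@H](COCc1ccccc1)C(=O)OC | intermediate
18 | dilithium alkoxide–enolate of 17 | [Li+].[Li+].C=C[C@H]([O-])C(COCc1ccccc1)=C([O-])OC | intermediate
19 | methyl (2R,3S)-2-[(benzyloxy)methyl]-3-hydroxy-2-methylpent-4-enoate | C=C[C@H](O)[C@@](C)(COCc1ccccc1)C(=O)OC | intermediate
20 | methyl (2R,3S)-2-[(benzyloxy)methyl]-2-methyl-3-[(Ar-acetyl)oxy]pent-4-enoate | C=C[C@H](OC(=O)Cc1cc(OC)c(C(C)C)c(OC)c1OC)[C@@](C)(COCc1ccccc1)C(=O)OC | intermediate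
21 | methyl (2R,3S)-2-(hydroxymethyl)-2-methyl-3-[(Ar-acetyl)oxy]pent-4-enoate | C=C[C@H](OC(=O)Cc1cc(OC)c(C(C)C)c(OC)c1OC)[C@@](C)(CO)C(=O)OC | intermediate
22 | methyl (2S,3S)-2-formyl-2-methyl-3-[(Ar-acetyl)oxy]pent-4-enoate | C=C[C@H](OC(=O)Cc1cc(OC)c(C(C)C)c(OC)c1OC)[C@@](C)(C=O)C(=O)OC | intermediate
23 | methyl (2S,3R)-2-ethenyl-3-methyl-6-oxo-5-Ar-3,6-dihydro-2H-pyran-3-carboxylate | C=C[C@@H]1OC(=O)C(c2cc(OC)c(C(C)C)c(OC)c2OC)=C[C@@]1(C)C(=O)OC | intermediate
24 | tert-butyl acetate | CC(=O)OC(C)(C)C | starting material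
25 | lithium 1-tert-butoxyethenolate | [Li+].[O-]C(=C)OC(C)(C)C | intermediate
26 | lithium enolate of the Michael adduct (lactone enolate C10=C20, CH2CO2tBu on C5 trans to the vinyl group) | [Li+].C=C[C@@H]1OC([O-])=C(c2cc(OC)c(C(C)C)c(OC)c2OC)[C@@H](CC(=O)OC(C)(C)C)[C@@]1(C)C(=O)OC | intermediate
27 | tert-butyldimethylsilyl ketene acetal of the same lactone | C=C[C@@H]1OC(O[Si](C)(C)C(C)(C)C)=C(c2cc(OC)c(C(C)C)c(OC)c2OC)[C@@H](CC(=O)OC(C)(C)C)[C@@]1(C)C(=O)OC | intermediate
28 | tert-butyldimethylsilyl ester of acid 29 | CC(C)(C)[Si](C)(C)OC(=O)[C@]1(c2cc(OC)c(C(C)C)c(OC)c2OC)CC=C[C@](C)(C(=O)OC)[C@@H]1CC(=O)OC(C)(C)C | intermediate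
29 | (1R,5S,6S)-6-(2-tert-butoxy-2-oxoethyl)-5-(methoxycarbonyl)-5-methyl-1-Ar-cyclohex-3-ene-1-carboxylic acid | OC(=O)[C@]1(c2cc(OC)c(C(C)C)c(OC)c2OC)CC=C[C@](C)(C(=O)OC)[C@@H]1CC(=O)OC(C)(C)C | intermediate
30 | (1R,2S,3S)-2-(2-tert-butoxy-2-oxoethyl)-3-(methoxycarbonyl)-3-methyl-1-Ar-cyclohexane-1-carboxylic acid | OC(=O)[C@]1(c2cc(OC)c(C(C)C)c(OC)c2OC)CCC[C@](C)(C(=O)OC)[C@@H]1CC(=O)OC(C)(C)C | intermediate
31 | methyl (1S,2R,3R)-2-(2-tert-butoxy-2-oxoethyl)-3-(hydroxymethyl)-1-methyl-3-Ar-cyclohexane-1-carboxylate | OC[C@]1(c2cc(OC)c(C(C)C)c(OC)c2OC)CCC[C@](C)(C(=O)OC)[C@@H]1CC(=O)OC(C)(C)C | intermediate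
32 | tert-butyl [(1S,5R,9R)-1-methyl-2-oxo-5-Ar-3-oxabicyclo[3.3.1]nonan-9-yl]acetate | CC(C)(C)OC(=O)C[C@@H]1[C@@]2(c3cc(OC)c(C(C)C)c(OC)c3OC)CCC[C@]1(C)C(=O)OC2 | intermediate
33 | [(1S,5R,9R)-1-methyl-2-oxo-5-Ar-3-oxabicyclo[3.3.1]nonan-9-yl]acetic acid | OC(=O)C[C@@H]1[C@@]2(c3cc(OC)c(C(C)C)c(OC)c3OC)CCC[C@]1(C)C(=O)OC2 | intermediate
34 | (4S,5R,10R)-11,12,14-trimethoxy-7-oxoabieta-8,11,13-trien-19,20-olide | COc1c(OC)c2c(c(OC)c1C(C)C)C(=O)C[C@@H]1[C@]23CCC[C@]1(C)C(=O)OC3 | intermediate
35 | (4S,5R,10R)-12-methoxy-7,11,14-trioxoabieta-8,12-dien-19,20-olide (the 11,14-quinone) | COC=1C(=O)C2=C(C(=O)C=1C(C)C)C(=O)C[C@@H]1[C@]23CCC[C@]1(C)C(=O)OC3 | intermediate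
36 | (4S,5R,10R)-11,14-dihydroxy-12-methoxy-7-oxoabieta-8,11,13-trien-19,20-olide | COc1c(O)c2c(c(O)c1C(C)C)C(=O)C[C@@H]1[C@]23CCC[C@]1(C)C(=O)OC3 | target

**Step count and risks**

Total step count: 16. Longest linear sequence: 12 steps (steps 5–16; the arene branch, steps 1–4 and 9–16, is equally long).

Step 12. What may go wrong: attack of the ester enolate on the lactone carbonyl or slow addition at the crowded C5; loss of the ketene acetal by hydrolysis or C-silylation; a slow [3,3] shift through the congested boat, with decomposition of the α-aryl ketene acetal on long heating. Fallback (Claisen rearrangement at the aldehyde oxidation level, without enolate or silyl group): it sets out from 23 and 24. The conjugate addition is run alone (LiN(iPr)2, THF, −78 °C; NH4Cl quench) to give saturated lactone F1. iBu2AlH (PhMe, −78 °C) should reduce the lactone carbonyl to lactol F2, and MsCl/Et3N should dehydrate this to cyclic enol ether F3. Heating (xylene, 140–160 °C) should effect the Claisen rearrangement of this allyl vinyl ether to cyclohexenecarbaldehyde F4, with the same boat-type chirality transfer. H2 with Pd/C then gives saturated aldehyde F5, and NaBH4 (MeOH) followed by the base of step 14 gives lactone 32, where the route is rejoined.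

Step 8. What may go wrong: β-elimination of benzyl oxide from the dianion (E1cB) in competition with C-methylation, or methylation on the wrong face. Fallback (the C3–C4 bond is made last, with both C4 substituents already in place): it sets out from acrolein 12. Commercial methyl 3-hydroxy-2-methylpropanoate is O-benzylated (benzyl 2,2,2-trichloroacetimidate, CF3SO3H cat.) to benzyl ether F6. Its lithium enolate (LiN(iPr)2, THF, −78 °C), whose geometry is fixed by chelation of lithium to the benzyloxy group, is added to 12; the Zimmerman–Traxler aldol should give mainly racemic hydroxy ester F7. A Sharpless kinetic resolution as in step 6 should leave the (2R,3S) enantiomer, which is 19.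

Step 3. What may go wrong: metalation at the other free ring position (future C8) or at both, which would place the side chain on the wrong carbon. Fallback (electrophilic substitution with a blocking group instead of metalation): it sets out from 5. N-Bromosuccinimide (MeCN) should brominate the more electron-rich position (future C8) to give aryl bromide F8. Friedel–Crafts alkylation of the one remaining ring position with ethyl chloro(methylsulfanyl)acetate and SnCl4 (CH2Cl2) should give thioether ester F9. Raney Ni (EtOH) should remove both the sulfur substituent and the bromine to give ethyl arylacetate F10, and LiOH (THF/H2O) gives acid 10.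

**Further compounds**

F1 | step 12 | methyl 4-(2-tert-butoxy-2-oxoethyl)-2-ethenyl-3-methyl-6-oxo-5-Ar-oxane-3-carboxylate (configuration at C2, C3, C4 as in 26; epimers at the aryl-bearing carbon) | C=C[C@@H]1OC(=O)C(c2cc(OC)c(C(C)C)c(OC)c2OC)[C@@H](CC(=O)OC(C)(C)C)[C@@]1(C)C(=O)OC
F2 | step 12 | corresponding lactol (6-hydroxyoxane) | C=C[C@@H]1OC(O)C(c2cc(OC)c(C(C)C)c(OC)c2OC)[C@@H](CC(=O)OC(C)(C)C)[C@@]1(C)C(=O)OC
F3 | step 12 | methyl 4-(2-tert-butoxy-2-oxoethyl)-2-ethenyl-3-methyl-5-Ar-3,4-dihydro-2H-pyran-3-carboxylate | C=C[C@@H]1OC=C(c2cc(OC)c(C(C)C)c(OC)c2OC)[C@@H](CC(=O)OC(C)(C)C)[C@@]1(C)C(=O)OC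
F4 | step 12 | methyl 6-(2-tert-butoxy-2-oxoethyl)-5-formyl-1-methyl-5-Ar-cyclohex-2-ene-1-carboxylate (configuration as in 29) | O=C[C@]1(c2cc(OC)c(C(C)C)c(OC)c2OC)CC=C[C@](C)(C(=O)OC)[C@@H]1CC(=O)OC(C)(C)C
F5 | step 12 | methyl 2-(2-tert-butoxy-2-oxoethyl)-3-formyl-1-methyl-3-Ar-cyclohexane-1-carboxylate (configuration as in 30) | O=C[C@]1(c2cc(OC)c(C(C)C)c(OC)c2OC)CCC[C@](C)(C(=O)OC)[C@@H]1CC(=O)OC(C)(C)C
F6 | step 8 | methyl 3-(benzyloxy)-2-methylpropanoate | COC(=O)C(C)COCc1ccccc1
F7 | step 8 | racemic methyl (2R*,3S*)-2-[(benzyloxy)methyl]-3-hydroxy-2-methylpent-4-enoate (racemate of 19; one enantiomer drawn) | C=C[C@H](O)[C@@](C)(COCc1ccccc1)C(=O)OC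
F8 | step 3 | 1-bromo-2,4,5-trimethoxy-3-(propan-2-yl)benzene | CC(C)c1c(OC)c(Br)cc(OC)c1OC
F9 | step 3 | ethyl [6-bromo-2,3,5-trimethoxy-4-(propan-2-yl)phenyl](methylsulfanyl)acetate | CCOC(=O)C(SC)c1c(Br)c(OC)c(C(C)C)c(OC)c1OC
F10 | step 3 | ethyl [2,3,5-trimethoxy-4-(propan-2-yl)phenyl]acetate | CCOC(=O)Cc1cc(OC)c(C(C)C)c(OC)c1OC
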